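(The numbers in the tables stem from a simulated flask for substances that don't exist; the scatter is artificial.)

Time is the same in cedar and ash: both stop at 8.0 h, and they differ in their charge of solid reagent.

| setting | blue | grey | cedar | ash |
|---|---|---|---|---|
| left-handed substrate | 0.10 M | 0.10 M | 0.10 M | 0.10 M |
| right-handed substrate | 0.10 M | 0.10 M | 0.10 M | 0.10 M |
| solid reagent | 2.8 equiv | 3.4 equiv | 3.00 equiv | 4.50 equiv |
| free catalyst | 0.05 mol% | 0.05 mol% | 0.05 mol% | 0.05 mol% |
| racemization catalyst | 0.2 mol% | 0.2 mol% | 0.2 mol% | 0.2 mol% |
| remark | run made earlier | run made earlier |  |  |
| time |  |  | 8.0 h | 8.0 h |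

| run | time / h | right-handed substrate / % | left-handed substrate / % |
|---|---|---|---|
| blue | 0.417 | 47.3 | 44.6 |
| blue | 0.833 | 43.7 | 37.6 |
| blue | 1.50 | 37.8 | 29.2 |
| blue | 3.00 | 26.3 | 16.2 |
| blue | 6.00 | 6.7 | 0.8 |
| grey | 0.417 | 48.9 | 47.0 |
| grey | 0.833 | 44.8 | 37.9 |
| grey | 1.50 | 39.7 | 31.7 |
| grey | 3.00 | 26.5 | 16.1 |
| grey | 6.00 | 9.6 | 1.2 |

(scatter of a reading: 1 percentage point)

- free catalyst is single-handed; left-handed substrate and right-handed substrate are mirror images of each other, charged as a racemate, each of them at the stated concentration
- solid, in amounts per volume of the solution: solid reagent
- at the start none of the solid reagent is in solution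
- an excess is the difference of the two amounts in percent of their sum
- an excess is below zero if the other one leads

- the winner by excess of right-handed substrate over left-handed substrate among what is left of the two; "neither" if no more than 2 percentage points parts them (cedar / ash / neither)
- excess of right-handed substrate over left-handed substrate among what is left of the two at the end, cedar
- excess of right-handed substrate over left-handed substrate among what is left of the two at the end, ash

At 3.00 h, blue had 42.5% of its two substrates left, and grey, with more solid reagent, had 42.6%. Within the scatter, the extra solid had bought no speed by then.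

I folded each charge into one number, the cover, 1.50 for cedar and 2.25 for ash: the solid reagent charged divided by the two substrates together, on my assumption of one unit of solid per unit of substrate. A cover above one makes the substrates the limiting reagent, and both flasks stood there. Full conversion should leave 33.3% of the solid reagent, solid or dissolved, in cedar and 55.6% in ash. So I expected no gap between cedar and ash. But one number was not enough: the cover has no clock in it, so it gave me no size for the excess.

The forecast said neither, with 88% for cedar and 88% for ash: “Cedar and ash should therefore match”.

The flasks gave neither, with 95.0% in cedar and 95.0% in ash, both above the forecast.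

    coupling partner + free catalyst + right-handed substrate → free catalyst + right-handed product (k = 110 M⁻² s⁻¹)
    coupling partner + free catalyst + left-handed substrate → free catalyst + left-handed product (k = 320 M⁻² s⁻¹)
    racemization catalyst → spent catalyst (k = 1.20 × 10⁻⁴ s⁻¹)
    solid reagent ⇌ coupling partner, rate k4*(cs4 - [coupling partner]) while solid is left; crystals form when [coupling partner] > cs4 (solubility = 37.0 mM, k = 4.20 × 10⁻⁴ s⁻¹)
    left-handed substrate + racemization catalyst ⇌ right-handed substrate + racemization catalyst, rate k5*[racemization catalyst]*[left-handed substrate] forward; the back reaction follows from the equilibrium constant (k = 0.630 M⁻¹ s⁻¹)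

Ash had converted 97.8% of its substrates by 8.0 h, so its cover gave 56.5% of the solid reagent left, solid or dissolved, and ash held 57%. The neighbouring flask, ash with 0.2 mol% of free catalyst, has the same cover of 2.25. Of its charge it kept 0% of the left-handed and 0% of the right-handed substrate, so the cover gave 55.6%, and that flask held 56%, solid or dissolved. Its excess stood at 99.4%.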